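**Plan**
- Retrosynthesis: the 6-OH is traced back to a 6-OMe and the 8-OMe to an 8-OH; ring C is then cut at O1–C8a, the diketone at C2–C3 and the aryl ketone at C4–C4a.
- Enabling feature: the oxygens on C5 and C8 of ring A are para to each other, so ring A can be carried as a 1,4-benzoquinone. Its only unsubstituted carbon (future C8a) is beta to the C5 carbonyl and to the C4 ketone and can accept the diketone enol oxygen (future O1).
- Forward: 1,2,3,4-tetramethoxybenzene (ring A) is acetylated (C4–C4a) with loss of the ortho methyl, the dianion is aroylated with the ring B acid chloride (C2–C3), and the para-methoxyphenol is oxidised to the acylquinone.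
- Ring C then closes by oxa-Michael addition (O1–C8a) and tautomerisation to the 5,8-dihydroxyflavone; methylation at O8 and chelation-directed demethylation at O6 complete the target.
- Stereochemistry: the target is achiral and has no stereocentre, so none has to be set.

Key step: step 4

Assumption: 1,2,3,4-tetramethoxybenzene and 3,4-dimethoxybenzoyl chloride are taken as catalogue chemicals, and the acylquinone 7 is taken to survive a short extractive work-up so that it can be used without chromatography.

**Step 1**
Reactants: 1 1,2,3,4-tetramethoxybenzene; 2 acetyl chloride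
Product: 4 2-hydroxy-3,4,5-trimethoxyacetophenone, via 2,3,4,5-tetramethoxyacetophenone 3 (not isolated)
Conditions: AlCl3 (2.5 equiv), CH2Cl2, 0 °C to rt; ice-water
Reagents that add atoms: none
Why: Friedel–Crafts acylation at one of the two equivalent free positions gives 3, whose carbonyl and ortho methoxy group chelate AlCl3 so that chloride cleaves only that methyl ether (chelation-directed ortho-demethylation of an aryl ketone).

**Step 2**
Reactants: 4 2-hydroxy-3,4,5-trimethoxyacetophenone; 5 3,4-dimethoxybenzoyl chloride
Product: 6 1-(2-hydroxy-3,4,5-trimethoxyphenyl)-3-(3,4-dimethoxyphenyl)propane-1,3-dione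
Conditions: LiN(SiMe3)2 (3.2 equiv), THF, –78 to –10 °C; then 5 (1.05 equiv), –78 °C to rt; aq. NH4Cl
Reagents that add atoms: none
Why: The phenoxide–enolate dianion of 4 is acylated at carbon by the acid chloride (one-pot variant of the Baker–Venkataraman and Claisen acylation of 2-hydroxyacetophenones), and any O-aroylated material rearranges to the same diketone under the excess base.

**Step 3**
Reactants: 6 1-(2-hydroxy-3,4,5-trimethoxyphenyl)-3-(3,4-dimethoxyphenyl)propane-1,3-dione
Product: 7 1-(4,5-dimethoxy-3,6-dioxocyclohexa-1,4-dien-1-yl)-3-(3,4-dimethoxyphenyl)propane-1,3-dione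
Conditions: PhI(OAc)2 (1.05 equiv), MeCN/H2O (4:1), 0 °C, 10 min; cold extractive work-up, used crude
Reagents that add atoms: water, O
Why: Oxidative demethylation of a para-methoxyphenol by a trivalent iodine reagent: water adds to the oxidised phenol at the methoxy-bearing para carbon and the hemiketal loses methanol to give the 1,4-benzoquinone, the pattern by which 2,3,4-trimethoxy-6-alkylphenols are converted into 2,3-dimethoxy-1,4-benzoquinones.

**Step 4**
Reactants: 7 1-(4,5-dimethoxy-3,6-dioxocyclohexa-1,4-dien-1-yl)-3-(3,4-dimethoxyphenyl)propane-1,3-dione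
Product: 8 5,8-dihydroxy-6,7-dimethoxy-2-(3,4-dimethoxyphenyl)chromen-4-one
Conditions: CF3CO2H (0.2 equiv), degassed CH2Cl2 (0.002 M), 0 °C to rt, Ar, dark; aq. Na2S2O4 wash
Reagents that add atoms: none
Why: Proposed new method: the enolised 1,3-diketone of 7 holds its outer enol oxygen within reach of the only unsubstituted quinone carbon (future C8a), which is beta to both the quinone carbonyl at future C5 and the side-chain ketone (future C4) and is therefore a doubly activated acceptor; acid-assisted conjugate addition forms O1–C8a, and enolisation of the resulting ene-dione to the aromatic hydroquinone makes the closure irreversible. The closest known reaction type is the intramolecular oxa-Michael addition of hydroxyl groups to quinones that gives chromans and benzofurans after tautomerisation, together with the general preference of nucleophiles for C3 of 2-acyl-1,4-benzoquinones. Ring C closes in a 6-endo-trig mode. No stereocentre is created. The step needs oxygen attack at C8a instead of 1,2-addition to the neighbouring quinone carbonyl or intermolecular C-alkylation by the diketone carbon: addition to the carbonyl is reversible and cannot aromatise, the diketone carbon and the inner oxygen could only close four-membered rings, and high dilution disfavours bimolecular paths. Dilution, the absence of base and exclusion of air should also hold back hydrogen transfer from product 8 to unreacted 7, and the dithionite wash should return any over-oxidised flavonequinone to 8.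

**Step 5**
Reactants: 8 5,8-dihydroxy-6,7-dimethoxy-2-(3,4-dimethoxyphenyl)chromen-4-one
Product: 9 5-hydroxy-6,7,8-trimethoxy-2-(3,4-dimethoxyphenyl)chromen-4-one
Conditions: Me2SO4 (1.05 equiv), K2CO3 (1.5 equiv), acetone, reflux, Ar
Reagents that add atoms: dimethyl sulfate, COS(=O)(=O)OC
Why: Williamson methylation of the free 8-hydroxyl; the 5-hydroxyl is tied up in a hydrogen bond to the C4 carbonyl and should stay unmethylated with one equivalent of reagent (classical partial methylation of 5,8-dihydroxyflavones).

**Step 6**
Reactants: 9 5-hydroxy-6,7,8-trimethoxy-2-(3,4-dimethoxyphenyl)chromen-4-one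
Product: 10 Pebrellin, 5,6-dihydroxy-7,8-dimethoxy-2-(3,4-dimethoxyphenyl)chromen-4-one
Conditions: AlBr3 (6 equiv), MeCN, 0 °C to rt; then 2% aq. HCl, 60 °C
Reagents that add atoms: none
Why: Chelation-directed selective ether cleavage: the aluminium phenoxide formed at O5 also binds the neighbouring 6-methoxy oxygen, so bromide should remove only that methyl group while the acetonitrile-moderated Lewis acid leaves the 7-, 8-, 3'- and 4'-methoxy groups alone, a selectivity precedented for 5-hydroxy-6,7,8-trimethoxyflavones.

**Compound list**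
1 | 1,2,3,4-tetramethoxybenzene | COc1ccc(OC)c(OC)c1OC | starting material
2 | acetyl chloride | CC(Cl)=O | starting material
3 | 2,3,4,5-tetramethoxyacetophenone | CC(=O)c1cc(OC)c(OC)c(OC)c1OC | intermediate (not isolated)
4 | 2-hydroxy-3,4,5-trimethoxyacetophenone | CC(=O)c1cc(OC)c(OC)c(OC)c1O | intermediate
5 | 3,4-dimethoxybenzoyl chloride | COc1ccc(C(Cl)=O)cc1OC | starting material
6 | 1-(2-hydroxy-3,4,5-trimethoxyphenyl)-3-(3,4-dimethoxyphenyl)propane-1,3-dione | COc1ccc(C(=O)CC(=O)c2cc(OC)c(OC)c(OC)c2O)cc1OC | intermediate
7 | 1-(4,5-dimethoxy-3,6-dioxocyclohexa-1,4-dien-1-yl)-3-(3,4-dimethoxyphenyl)propane-1,3-dione | COC1=C(OC)C(=O)C(C(=O)CC(=O)c2ccc(OC)c(OC)c2)=CC1=O | intermediate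
8 | 5,8-dihydroxy-6,7-dimethoxy-2-(3,4-dimethoxyphenyl)chromen-4-one | COc1ccc(-c2cc(=O)c3c(O)c(OC)c(OC)c(O)c3o2)cc1OC | intermediate
9 | 5-hydroxy-6,7,8-trimethoxy-2-(3,4-dimethoxyphenyl)chromen-4-one | COc1ccc(-c2cc(=O)c3c(O)c(OC)c(OC)c(OC)c3o2)cc1OC | intermediate
10 | Pebrellin, 5,6-dihydroxy-7,8-dimethoxy-2-(3,4-dimethoxyphenyl)chromen-4-one | COc1ccc(-c2cc(=O)c3c(O)c(O)c(OC)c(OC)c3o2)cc1OC | target

Total step count: 6. Longest linear sequence: 6 steps (1 to 10).

**Steps most likely to fail**

Step 4. The quinone may be consumed faster than ring C closes, either by intermolecular carbon–carbon Michael addition of the diketone carbon or by hydrogen transfer from the product hydroquinone to unreacted quinone. The enol oxygen may also add reversibly to the quinone carbonyl and never reach C8a. The fallback uses known flavone chemistry; it sets out from 5 and returns at 8. The dianion of commercial 1-(6-hydroxy-2,3,4-trimethoxyphenyl)ethanone F1 (LiN(SiMe3)2, THF) would be aroylated with 5 to give 1-(6-hydroxy-2,3,4-trimethoxyphenyl)-3-(3,4-dimethoxyphenyl)propane-1,3-dione F2. Cyclodehydration (H2SO4, AcOH, 100 °C) should give 5,6,7-trimethoxy-2-(3,4-dimethoxyphenyl)chromen-4-one F3. BCl3 in CH2Cl2 at low temperature would then cleave only the peri 5-methyl ether to give 5-hydroxy-6,7-dimethoxy-2-(3,4-dimethoxyphenyl)chromen-4-one F4. Elbs persulfate oxidation (K2S2O8, aq. KOH/pyridine) should introduce oxygen para to the 5-hydroxyl as 5-hydroxy-6,7-dimethoxy-2-(3,4-dimethoxyphenyl)-4-oxochromen-8-yl hydrogen sulfate F5, and hot dilute HCl would hydrolyse this to 8.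

Step 3. The iodine oxidant may attack the enolised diketone instead of the phenol, water may add ortho instead of para, or the quinone may ring-close prematurely in the oxidising medium and be over-oxidised. The fallback sets the oxidation level before the diketone exists and makes the quinone by a neutral dehydrogenation; it sets out from 4 and returns at 7. Oxidation of 4 itself with PhI(OAc)2 in aqueous MeCN should give 2-acetyl-5,6-dimethoxycyclohexa-2,5-diene-1,4-dione F6, and reduction with aq. Na2S2O4 would give 1-(2,5-dihydroxy-3,4-dimethoxyphenyl)ethanone F7. Carbon-aroylation of its trianion (LiN(SiMe3)2, 4.5 equiv, THF, then 5) should give 1-(2,5-dihydroxy-3,4-dimethoxyphenyl)-3-(3,4-dimethoxyphenyl)propane-1,3-dione F8. Dehydrogenation of this hydroquinone with Ag2O and Na2SO4 in Et2O would deliver 7 in a medium free of acid and of excess oxidant.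

Step 6. Ether cleavage may not stop at the 6-methoxy group and may also strip the 7-, 8- or ring B methyl ethers, or it may fail to distinguish the 6- from the 7-methoxy group. The fallback avoids ether cleavage altogether; it sets out from 8, bypasses 9 and returns at 10. A Wessely–Moser isomerisation of 8 (conc. HCl/AcOH, reflux, Ar) would open ring C to 1-(2,3,6-trihydroxy-4,5-dimethoxyphenyl)-3-(3,4-dimethoxyphenyl)propane-1,3-dione F9. Reclosure through the former 5-hydroxyl turns the 5,8-dihydroxy-6,7-dimethoxy pattern into the 5,6-dihydroxy-7,8-dimethoxy pattern of 10. The equilibrium is expected to lie toward the 5,6-dihydroxy isomer, and 10 would have to be separated from any remaining 8.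

**Further compounds**
F1 | step 4 | 1-(6-hydroxy-2,3,4-trimethoxyphenyl)ethanone | CC(=O)c1c(O)cc(OC)c(OC)c1OC
F2 | step 4 | 1-(6-hydroxy-2,3,4-trimethoxyphenyl)-3-(3,4-dimethoxyphenyl)propane-1,3-dione | COc1ccc(C(=O)CC(=O)c2c(O)cc(OC)c(OC)c2OC)cc1OC
F3 | step 4 | 5,6,7-trimethoxy-2-(3,4-dimethoxyphenyl)chromen-4-one | COc1ccc(-c2cc(=O)c3c(OC)c(OC)c(OC)cc3o2)cc1OC
F4 | step 4 | 5-hydroxy-6,7-dimethoxy-2-(3,4-dimethoxyphenyl)chromen-4-one | COc1ccc(-c2cc(=O)c3c(O)c(OC)c(OC)cc3o2)cc1OC
F5 | step 4 | 5-hydroxy-6,7-dimethoxy-2-(3,4-dimethoxyphenyl)-4-oxochromen-8-yl hydrogen sulfate | COc1ccc(-c2cc(=O)c3c(O)c(OC)c(OC)c(OS(=O)(=O)O)c3o2)cc1OC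
F6 | step 3 | 2-acetyl-5,6-dimethoxycyclohexa-2,5-diene-1,4-dione | CC(=O)C1=CC(=O)C(OC)=C(OC)C1=O
F7 | step 3 | 1-(2,5-dihydroxy-3,4-dimethoxyphenyl)ethanone | CC(=O)c1cc(O)c(OC)c(OC)c1O
F8 | step 3 | 1-(2,5-dihydroxy-3,4-dimethoxyphenyl)-3-(3,4-dimethoxyphenyl)propane-1,3-dione | COc1ccc(C(=O)CC(=O)c2cc(O)c(OC)c(OC)c2O)cc1OC
F9 | step 6 | 1-(2,3,6-trihydroxy-4,5-dimethoxyphenyl)-3-(3,4-dimethoxyphenyl)propane-1,3-dione | COc1ccc(C(=O)CC(=O)c2c(O)c(O)c(OC)c(OC)c2O)cc1OC
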